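The oxocane (O, C6–C12; chain numbered from the alkyne carbon C1 to C15) is disconnected across the ring. Its C7 chloride is vicinal to the C6–O bond and its C9 chloride sits opposite the oxygen, four bonds away on either side: the signature of a transannular O–C9 bond. The precursor is therefore a 2,5-cis tetrahydrofuran (O, C9–C12) with a cis C6=C7 alkene. One operation, a chloronium-triggered ring expansion, forms O–C6 and C7–Cl, passes through a bicyclic oxonium ion and lets chloride cut O–C9 with inversion, setting C6, C7 and C9. C9 and C10 are bought as 2-deoxy-D-ribose; C12 and C13 are relayed by an osmium-catalysed oxidative cyclisation.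

Key step: step 9

Remark: 2-deoxy-D-ribose is written in its open-chain form. Chlorodiethylsulfonium hexachloroantimonate (Et2SCl·SbCl6) is assumed to be accessible in one operation from Et2S, Cl2 and SbCl5. Ring A is the tetrahydrofuran (O, C9–C12) and ring B the transient five-membered ring (O, C6–C9).

Step 1
Reactants: 1 2-deoxy-D-ribose; 2 propyltriphenylphosphonium bromide
Product: 3 (2R,3S,5Z)-oct-5-ene-1,2,3-triol
Conditions: 2 (3.5 equiv), KN(SiMe3)2 (3.4 equiv), THF, 0 °C; then 1, THF/DMSO, −20 °C to rt
Reagents that add atoms: propyltriphenylphosphonium bromide (2), CCC[P+](c1ccccc1)(c1ccccc1)c1ccccc1.[Br-]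
Why: Wittig olefination of the aldehyde form of the lactol with a non-stabilised ylide under salt-free conditions should give the Z alkene (needed later for C13), leaves C9 and C10 as bought, and the excess ylide covers the three hydroxyl protons.

Step 2
Reactants: 3 (2R,3S,5Z)-oct-5-ene-1,2,3-triol
Product: 4 (2R,3S,5R)-2-(hydroxymethyl)-5-[(1S)-1-hydroxypropyl]oxolan-3-ol
Conditions: OsO4 (5 mol%), Me3NO·2H2O (4 equiv), CF3CO2H, acetone/H2O, rt
Reagents that add atoms: trimethylamine N-oxide, C[N+](C)(C)[O-]
Why: Donohoe-type osmium-catalysed oxidative cyclisation, in which the terminal 1,2-diol binds osmium and O9 plus one oxo ligand add to the same face of the alkene in one [3+2] event, so only the 2,5-cis ring can form (C12 controlled by C9) and the Z geometry becomes the (S)-carbinol at C13.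

Step 3
Reactants: 4 (2R,3S,5R)-2-(hydroxymethyl)-5-[(1S)-1-hydroxypropyl]oxolan-3-ol
Product: 5 disiloxane-bridged alcohol: 4 with the ring 3-O and the CH2O oxygen joined by a 1,1,3,3-tetraisopropyldisiloxane-1,3-diyl group, (1S)-carbinol at C13 free
Conditions: (i-Pr2SiCl)2O (1.05 equiv), pyridine, 0 °C to rt
Reagents that add atoms: 1,3-dichloro-1,1,3,3-tetraisopropyldisiloxane, CC(C)[Si](Cl)(C(C)C)O[Si](Cl)(C(C)C)C(C)C
Why: Markiewicz-type diol protection, where the primary hydroxyl reacts first and the second Si–Cl closes the eight-membered ring onto the ring hydroxyl as in 3',5'-protection of 2'-deoxynucleosides, which singles out the C13 carbinol.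

Step 4
Reactants: 5 disiloxane-bridged alcohol
Product: 6 disiloxane-bridged bromide, (1R)-1-bromopropyl at the ring 5-position
Conditions: CBr4, PPh3, 2,6-lutidine, toluene, 60 °C
Reagents that add atoms: carbon tetrabromide, BrC(Br)(Br)Br
Why: Appel bromination, an SN2 displacement of the alkoxyphosphonium by bromide, should convert (13S)-OH into (13R)-Br with inversion while the base buffers HBr and protects the disiloxane.

Step 5
Reactants: 6 disiloxane-bridged bromide
Product: 7 (2R,3S,5R)-5-[(1R)-1-bromopropyl]-2-(hydroxymethyl)oxolan-3-ol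
Conditions: HF·pyridine, THF/pyridine, 0 °C to rt
Reagents that add atoms: none
Why: Fluoride-mediated Si–O cleavage under non-basic conditions frees both hydroxyls without forming an alkoxide that could displace the cis-disposed secondary bromide.

Step 6
Reactants: 7 (2R,3S,5R)-5-[(1R)-1-bromopropyl]-2-(hydroxymethyl)oxolan-3-ol; 8 pent-1-en-4-yne
Product: 10 (2R,3S,5R)-5-[(1R)-1-bromopropyl]-2-(hex-5-en-2-yn-1-yl)oxolan-3-ol, via primary triflate 9 (not isolated)
Conditions: Tf2O (1.1 equiv), 2,6-lutidine, CH2Cl2, −78 °C; then LiC≡CCH2CH=CH2 (from 8 and n-BuLi, 3 equiv), THF/DMPU, −78 to −20 °C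
Reagents that add atoms: pent-1-en-4-yne (8), C=CCC#C
Why: Selective triflation of the primary hydroxyl followed by SN2 alkylation of a lithium acetylide builds the C7–C8 bond; the trans relation of C8 and O10 rules out oxetane formation and the hindered secondary bromide should be inert below −20 °C.

Step 7
Reactants: 10 (2R,3S,5R)-5-[(1R)-1-bromopropyl]-2-(hex-5-en-2-yn-1-yl)oxolan-3-ol
Product: 11 (2R,3S,5R)-5-[(1R)-1-bromopropyl]-2-[(2Z)-hexa-2,5-dien-1-yl]oxolan-3-ol
Conditions: H2 (1 atm), Pd/CaCO3 poisoned with Pb(OAc)2, quinoline, EtOAc, rt, stopped after one equivalent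
Reagents that add atoms: none
Why: Lindlar semihydrogenation delivers H2 syn to the internal alkyne and should give the Z C6=C7 alkene required for the C6/C7 relationship, leaving the terminal alkene and the alkyl bromide untouched.

Step 8
Reactants: 11 (2R,3S,5R)-5-[(1R)-1-bromopropyl]-2-[(2Z)-hexa-2,5-dien-1-yl]oxolan-3-ol
Product: 12 (2R,3S,5R)-5-[(1R)-1-bromopropyl]-2-[(2Z)-hexa-2,5-dien-1-yl]oxolan-3-yl acetate
Conditions: Ac2O, pyridine, DMAP (cat.), CH2Cl2, rt
Reagents that add atoms: acetic anhydride, CC(=O)OC(C)=O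
Why: DMAP-catalysed acylation installs the acetate of the target and at the same time removes O10 as a competing nucleophile for the next step.

Step 9
Reactants: 12 (2R,3S,5R)-5-[(1R)-1-bromopropyl]-2-[(2Z)-hexa-2,5-dien-1-yl]oxolan-3-yl acetate
Product: 14 (2R,4S,5S,7S,8S)-2-[(1R)-1-bromopropyl]-5,7-dichloro-8-(prop-2-en-1-yl)oxocan-4-yl acetate, via bicyclic oxonium salt 13 (not isolated)
Conditions: Et2SCl·SbCl6 (1.05 equiv), CH2Cl2, −78 °C, 5 min; then n-Bu4NCl (5 equiv), −78 to −40 °C
Reagents that add atoms: chlorodiethylsulfonium hexachloroantimonate, CC[S+](Cl)CC.Cl[Sb-](Cl)(Cl)(Cl)(Cl)Cl; tetrabutylammonium chloride, CCCC[N+](CCCC)(CCCC)CCCC.[Cl-]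
Why: Proposed new method: the sulfonium salt transfers Cl+ to the cis C6=C7 alkene while the ring oxygen opens the chloriranium at C6 anti to chlorine (5-endo closure of ring B), giving the cis-fused 1-oxoniabicyclo[3.3.0]octane 13; chloride then attacks the ring-fusion carbon C9 with inversion and cuts the shared O–C9 bond, so the eight-membered ring arises from O–C6 closure plus O–C9 scission, a ring expansion by three atoms. The closest known reaction types are the bromonium-induced ring expansion of alkenyl tetrahydrofurans terminated by a neighbouring carbonyl oxygen and the opening of preformed trialkyloxonium ions of this family by halide; new here is chloronium initiation combined with intermolecular chloride attack at the fusion carbon. C6 and C7 follow from anti addition across the Z alkene and from exo folding of the chain on the convex face of the bicycle (the endo mode would drive the C5 chain into the bromopropyl arm on C12), so both are relayed from C9 and C12, and C9 is inverted stereospecifically. The step needs chemoselectivity for the 1,2-disubstituted alkene over the terminal vinyl, which is secured by its higher electron density and by the fact that only it can be assisted by the ring oxygen. It also needs chloride to attack C9 and not C6 or C12: C6 is retarded by the new vicinal C–Cl dipole and C12 by the branched bromine-bearing neighbour on the concave face, whereas cleavage at C9 releases both five-membered rings. This regioselectivity is the main uncertainty, and the low temperature and high chloride concentration are meant to outrun participation by the C10 acetate.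

Step 10
Reactants: 14 (2R,4S,5S,7S,8S)-2-[(1R)-1-bromopropyl]-5,7-dichloro-8-(prop-2-en-1-yl)oxocan-4-yl acetate; 15 (E)-but-2-enal
Product: 16 (2R,4S,5S,7S,8S)-2-[(1R)-1-bromopropyl]-5,7-dichloro-8-[(2E)-4-oxobut-2-en-1-yl]oxocan-4-yl acetate
Conditions: 15 (10 equiv), second-generation Hoveyda–Grubbs catalyst (5 mol%), CH2Cl2, 40 °C
Reagents that add atoms: (E)-but-2-enal (15), C/C=C/C=O
Why: Olefin cross-metathesis of the terminal allyl group with an excess of an electron-poor partner should give the E enal under thermodynamic control, and nothing else in 14 is metathesis-active.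

Step 11
Reactants: 16 (2R,4S,5S,7S,8S)-2-[(1R)-1-bromopropyl]-5,7-dichloro-8-[(2E)-4-oxobut-2-en-1-yl]oxocan-4-yl acetate
Product: 17 (2R,4S,5S,7S,8S)-2-[(1R)-1-bromopropyl]-5,7-dichloro-8-[(2E)-pent-2-en-4-yn-1-yl]oxocan-4-yl acetate
Conditions: Me3SiCHN2, LiN(i-Pr)2, THF, −78 °C; then 16, −78 to 0 °C
Reagents that add atoms: trimethylsilyldiazomethane, C[Si](C)(C)C=[N+]=[N-]
Why: Colvin rearrangement (1,2-addition of the lithiated diazo reagent, Peterson-type loss of silanolate, loss of N2 and 1,2-hydride shift of the alkylidene carbene) should give the terminal alkyne with the E alkene intact, the aldehyde reacting far faster than the acetate at −78 °C.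

Compound list
1 | 2-deoxy-D-ribose, open-chain form (3S,4R)-3,4,5-trihydroxypentanal | OC[C@@H](O)[C@@H](O)CC=O | starting material
2 | propyltriphenylphosphonium bromide | CCC[P+](c1ccccc1)(c1ccccc1)c1ccccc1.[Br-] | starting material
3 | (2R,3S,5Z)-oct-5-ene-1,2,3-triol | OC[C@@H](O)[C@@H](O)C/C=C\CC | intermediate
4 | (2R,3S,5R)-2-(hydroxymethyl)-5-[(1S)-1-hydroxypropyl]oxolan-3-ol | OC[C@H]1O[C@@H]([C@@H](O)CC)C[C@@H]1O | intermediate
5 | (1S)-1-[(2R,4S,5R)-4-hydroxy-5-(hydroxymethyl)oxolan-2-yl]propan-1-ol with the ring 4-O and the CH2O oxygen bridged by 1,1,3,3-tetraisopropyldisiloxane-1,3-diyl | CC[C@H](O)[C@H]1C[C@@H]2O[Si](C(C)C)(C(C)C)O[Si](C(C)C)(C(C)C)OC[C@H]2O1 | intermediate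
6 | the same disiloxane-bridged oxolane carrying a (1R)-1-bromopropyl group in place of the carbinol | CC[C@@H](Br)[C@H]1C[C@@H]2O[Si](C(C)C)(C(C)C)O[Si](C(C)C)(C(C)C)OC[C@H]2O1 | intermediate
7 | (2R,3S,5R)-5-[(1R)-1-bromopropyl]-2-(hydroxymethyl)oxolan-3-ol | OC[C@H]1O[C@@H]([C@H](Br)CC)C[C@@H]1O | intermediate
8 | pent-1-en-4-yne | C=CCC#C | starting material
9 | [(2R,3S,5R)-5-[(1R)-1-bromopropyl]-3-hydroxyoxolan-2-yl]methyl trifluoromethanesulfonate | O=S(=O)(OC[C@H]1O[C@@H]([C@H](Br)CC)C[C@@H]1O)C(F)(F)F | intermediate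
10 | (2R,3S,5R)-5-[(1R)-1-bromopropyl]-2-(hex-5-en-2-yn-1-yl)oxolan-3-ol | C=CCC#CC[C@H]1O[C@@H]([C@H](Br)CC)C[C@@H]1O | intermediate
11 | (2R,3S,5R)-5-[(1R)-1-bromopropyl]-2-[(2Z)-hexa-2,5-dien-1-yl]oxolan-3-ol | C=CC/C=C\C[C@H]1O[C@@H]([C@H](Br)CC)C[C@@H]1O | intermediate
12 | (2R,3S,5R)-5-[(1R)-1-bromopropyl]-2-[(2Z)-hexa-2,5-dien-1-yl]oxolan-3-yl acetate | C=CC/C=C\C[C@H]1O[C@@H]([C@H](Br)CC)C[C@@H]1OC(C)=O | intermediate
13 | cis-fused 1-oxoniabicyclo[3.3.0]octane hexachloroantimonate: O+ bonded to C6, C9 and C12; allyl (exo) on C6, Cl (exo) on C7, acetoxy on C10, (1R)-1-bromopropyl on C12; (6S,7S,9R,10S,12R) | C=CC[C@H]1[C@@H](Cl)C[C@@H]2[C@@H](OC(C)=O)C[C@H]([C@H](Br)CC)[O+]12.Cl[Sb-](Cl)(Cl)(Cl)(Cl)Cl | intermediate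
14 | (2R,4S,5S,7S,8S)-2-[(1R)-1-bromopropyl]-5,7-dichloro-8-(prop-2-en-1-yl)oxocan-4-yl acetate | C=CC[C@@H]1O[C@@H]([C@H](Br)CC)C[C@H](OC(C)=O)[C@@H](Cl)C[C@@H]1Cl | intermediate
15 | (E)-but-2-enal (crotonaldehyde) | C/C=C/C=O | starting material
16 | (2R,4S,5S,7S,8S)-2-[(1R)-1-bromopropyl]-5,7-dichloro-8-[(2E)-4-oxobut-2-en-1-yl]oxocan-4-yl acetate | O=C/C=C/C[C@@H]1O[C@@H]([C@H](Br)CC)C[C@H](OC(C)=O)[C@@H](Cl)C[C@@H]1Cl | intermediate
17 | (2R,4S,5S,7S,8S)-2-[(1R)-1-bromopropyl]-5,7-dichloro-8-[(2E)-pent-2-en-4-yn-1-yl]oxocan-4-yl acetate | C#C/C=C/C[C@@H]1O[C@@H]([C@H](Br)CC)C[C@H](OC(C)=O)[C@@H](Cl)C[C@@H]1Cl | target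

Total step count: 11. Longest linear sequence: 11 steps (the route is fully linear from 1).

Steps most likely to fail

Step 9 (Proposed new method). Chloride may open the oxonium ion at C6 or C12 instead of C9, returning a vicinal dichloride or a ring-switched tetrahydrofuran. The acetate may also open it at C9 before chloride arrives, or chloride may capture the chloriranium before the ring oxygen does. The fallback separates ring expansion from C–Cl bond formation and uses the established carbonyl-terminated mode of this ring expansion. It sets out from 12, which is treated with Et2SCl·SbCl6 alone. The C10 acetate carbonyl then opens the oxonium ion at C9 in a five-membered closure, as in classical acyloxonium chemistry, to give the ring-expanded 2-methyl-1,3-dioxolan-2-ylium salt F1. Aqueous NaHCO3 should hydrolyse it to the C9 alcohol C10 acetate F2, whose C9–O bond lies on the face the chlorine must occupy. Its acyl-migration isomer F3 would be equilibrated with F2 under mild base and recycled. Stereoretentive chlorination of F2 (SOCl2, then catalytic TiCl4, front-side return from the chlorosulfite) comes back to the route at 14.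

Step 4. The ring oxygen may participate during activation of the C13 carbinol, giving retention or enlargement to a tetrahydropyran, and HBr may be eliminated. The fallback forms the C12–O and C13–Br bonds together and never activates an alcohol next to the ring. It sets out from 3, whose primary and C10 hydroxyls are bridged with (i-Pr2SiCl)2O in pyridine to give the disiloxane-bridged (Z)-alkenol F4 with the C9 hydroxyl free. N-Bromosuccinimide in CH2Cl2 at 0 °C should then effect anti 5-exo bromoetherification across the Z alkene. This comes back to the route at 6, after separation from the 2,5-trans ring isomer that this substrate-controlled closure may also give.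

Step 11. The basic diazo reagent may cleave or attack the acetate, eliminate HCl or HBr, or trigger vinylogous opening of the ring ether through the enal. The fallback builds the enyne under non-basic conditions and sets out from 14. Oxidative cleavage of the allyl group (OsO4 cat., NaIO4, 2,6-lutidine, dioxane/H2O) should give the aldehyde F5. Takai olefination (CHI3, CrCl2, THF, 0 °C) should give the (E)-vinyl iodide F6. Sonogashira coupling with trimethylsilylacetylene (Pd(PPh3)4, CuI, i-Pr2NH) should give the silyl enyne F7. Buffered desilylation (n-Bu4NF, AcOH, THF, 0 °C) comes back to the route at 17.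

Further compounds
F1 | step 9 | ring-expanded 2-methyl-1,3-dioxolan-2-ylium hexachloroantimonate spanning O9 and O10 of the oxocane (C7–Cl, C6-allyl, C12-(1R)-1-bromopropyl) | C=CC[C@@H]1O[C@@H]([C@H](Br)CC)C[C@@H]2OC(C)=[O+][C@H]2C[C@@H]1Cl.Cl[Sb-](Cl)(Cl)(Cl)(Cl)Cl
F2 | step 9 | (2R,4S,5S,7S,8S)-2-[(1R)-1-bromopropyl]-7-chloro-5-hydroxy-8-(prop-2-en-1-yl)oxocan-4-yl acetate | C=CC[C@@H]1O[C@@H]([C@H](Br)CC)C[C@H](OC(C)=O)[C@@H](O)C[C@@H]1Cl
F3 | step 9 | (2R,4S,5S,7S,8S)-2-[(1R)-1-bromopropyl]-7-chloro-4-hydroxy-8-(prop-2-en-1-yl)oxocan-5-yl acetate | C=CC[C@@H]1O[C@@H]([C@H](Br)CC)C[C@H](O)[C@@H](OC(C)=O)C[C@@H]1Cl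
F4 | step 4 | (7R,8S)-8-[(2Z)-pent-2-en-1-yl]-2,2,4,4-tetraisopropyl-1,3,5,2,4-trioxadisilocan-7-ol (triol 3 with O8 and O10 bridged, C9–OH free) | CC/C=C\C[C@@H]1O[Si](C(C)C)(C(C)C)O[Si](C(C)C)(C(C)C)OC[C@H]1O
F5 | step 11 | (2R,4S,5S,7S,8S)-2-[(1R)-1-bromopropyl]-5,7-dichloro-8-(2-oxoethyl)oxocan-4-yl acetate | O=CC[C@@H]1O[C@@H]([C@H](Br)CC)C[C@H](OC(C)=O)[C@@H](Cl)C[C@@H]1Cl
F6 | step 11 | (2R,4S,5S,7S,8S)-2-[(1R)-1-bromopropyl]-5,7-dichloro-8-[(2E)-3-iodoprop-2-en-1-yl]oxocan-4-yl acetate | I/C=C/C[C@@H]1O[C@@H]([C@H](Br)CC)C[C@H](OC(C)=O)[C@@H](Cl)C[C@@H]1Cl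
F7 | step 11 | (2R,4S,5S,7S,8S)-2-[(1R)-1-bromopropyl]-5,7-dichloro-8-[(2E)-5-(trimethylsilyl)pent-2-en-4-yn-1-yl]oxocan-4-yl acetate | C[Si](C)(C)C#C/C=C/C[C@@H]1O[C@@H]([C@H](Br)CC)C[C@H](OC(C)=O)[C@@H](Cl)C[C@@H]1Cl
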